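**Plan**

- Retrosynthesis: the C15 ester and the two O-acyl bonds are cut first, then C12–C13 (alkylborane/enol triflate coupling), which leaves a C9-vinyl decalin. The 6β,7α-diol is taken back to a C6 ketone (C7–O by enolate oxidation), and ring B is then cut at C7–C8 and C9–C10.
- Enabling feature: ring B (C5–C10) is a cyclohexene whose C8=C9 bond lies opposite C5–C6 and whose C6 carries oxygen. It is therefore the [4+2] adduct of the 2-oxy-diene C7=C6(O)–C5=C10 (silyl enol ether of 1-acetyl-2,6,6-trimethylcyclohexene, ring A intact) and the alkyne C8≡C9 of but-2-ynal (methyl on C8, C11 as CHO on C9).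
- Forward: ring A is bought (β-cyclocitral); ring B arises in the cycloaddition; C11 is methylenated, the C6 ketone is unmasked, O7 and O6 are introduced and acylated; the C12–C15 chain is joined last and its ester is cleaved.
- Stereochemistry: C10 from the chiral amine catalyst in the cycloaddition; C5 (protonation), C7 (enolate hydroxylation) and C6 (hydride) are relayed from C10 by attack on the α face; the 13E geometry comes from an (E)-enol triflate.

Key step: step 5

Remark: ring atoms carry labdane numbers (C1–C10; C11 on C9; C17 = methyl on C8; C20 = methyl on C10), and β denotes the face of the C10 methyl group.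

**Step 1**
Reactants: 1 β-cyclocitral (2,6,6-trimethylcyclohex-1-ene-1-carbaldehyde)
Product: 2 1-(2,6,6-trimethylcyclohex-1-en-1-yl)ethan-1-ol (racemic)
Conditions: MeMgBr, Et2O, 0 °C; aq. NH4Cl
Reagents that add atoms: methylmagnesium bromide, C[Mg]Br
Why: Grignard 1,2-addition to the hindered enal carbonyl gives the secondary allylic alcohol, whose stereocentre is removed in step 2 and is therefore made as the racemate.

**Step 2**
Reactants: 2 1-(2,6,6-trimethylcyclohex-1-en-1-yl)ethan-1-ol
Product: 3 1-(2,6,6-trimethylcyclohex-1-en-1-yl)ethan-1-one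
Conditions: Dess–Martin periodinane, NaHCO3, CH2Cl2, 0 °C → rt
Reagents that add atoms: none
Why: Dess–Martin oxidation of a secondary allylic alcohol gives the methyl ketone under buffered conditions that leave the tetrasubstituted alkene in place.

**Step 3**
Reactants: 3 1-(2,6,6-trimethylcyclohex-1-en-1-yl)ethan-1-one
Product: 4 triisopropyl{[1-(2,6,6-trimethylcyclohex-1-en-1-yl)ethenyl]oxy}silane (diene C7=C6(OTIPS)–C5=C10)
Conditions: TIPSOTf, Et3N, CH2Cl2, 0 °C → rt
Reagents that add atoms: triisopropylsilyl trifluoromethanesulfonate, CC(C)[Si](C(C)C)(C(C)C)OS(=O)(=O)C(F)(F)F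
Why: Soft enolisation of the methyl ketone (silyl triflate/amine) removes a proton from the acetyl CH3 and gives the cross-conjugated 2-silyloxydiene; the bulky TIPS group is chosen so that the enol ether survives step 5.

**Step 4**
Reactants: 5 but-2-yn-1-ol
Product: 6 but-2-ynal
Conditions: MnO2, CH2Cl2, rt; filtered solution used directly
Reagents that add atoms: none
Why: Activated manganese dioxide oxidises the propargylic alcohol to the ynal without over-oxidation, and the volatile aldehyde is used as a dried solution.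

**Step 5**
Reactants: 4 triisopropyl{[1-(2,6,6-trimethylcyclohex-1-en-1-yl)ethenyl]oxy}silane; 6 but-2-ynal
Product: 9 (8aS)-2,5,5,8a-tetramethyl-4-[(triisopropylsilyl)oxy]-3,5,6,7,8,8a-hexahydronaphthalene-1-carbaldehyde, via alkynyl iminium trifluoroacetate 7 (not isolated), via cycloadduct iminium trifluoroacetate 8 (not isolated)
Conditions: cis-5-benzyl-2-tert-butyl-3-methylimidazolidin-4-one·CF3CO2H (20 mol %, enantiomer giving the 8aS aldehyde), Et2O, −40 → −10 °C
Reagents that add atoms: none
Why: Proposed new method: the amine salt condenses with 6 to the alkynyl iminium ion 7, the unsubstituted enol-ether terminus C7 of 4 adds to its β-carbon C8, and the allenamine carbon C9 so formed closes on C10, the tertiary end of the silyloxyallyl cation, on the same face of the alkyne, that is a concerted but strongly asynchronous [4+2] cycloaddition, after which hydrolysis of 8 returns the catalyst. The closest known reactions are the imidazolidinone-catalysed Diels–Alder reactions of ynals with 2-vinylindoles, which also create an all-carbon quaternary centre, the iminium-catalysed Mukaiyama–Michael reaction of silyl enol ethers, and the thermal Diels–Alder reaction of 2,6,6-trimethyl-1-vinylcyclohexene with acetylenic esters; what is new is their combination on a 2-silyloxydiene with a fully substituted terminus. Ring B is closed in the [4+2] mode, the second bond by 6-endo attack of C9 on C10. The only new stereocentre, C10, is controlled by the catalyst, whose benzyl group shields one face of the iminium ion: whether the endo arrangement of the diene below the iminium nitrogen or the exo mode prevails, the catalyst enantiomer is chosen to give the 8aS adduct (the sense is to be secured by correlation at the stage of 14). The step needs 1,4- instead of 1,2-attack on the aldehyde, which iminium activation secures, and the orientation C7→C8 and C9→C10, which the substrate secures because the C6 silyloxy group makes C7 the nucleophilic terminus and the two alkyl groups on C10 stabilise positive charge there. Closure of C9 on C6 to a cyclobutene is strained and reversible, so the six-membered ring should be the product.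

**Step 6**
Reactants: 9 (8aS)-2,5,5,8a-tetramethyl-4-[(triisopropylsilyl)oxy]-3,5,6,7,8,8a-hexahydronaphthalene-1-carbaldehyde
Product: 10 triisopropyl{[(4aR)-4-ethenyl-3,4a,8,8-tetramethyl-2,4a,5,6,7,8-hexahydronaphthalen-1-yl]oxy}silane
Conditions: Ph3PCH3Br, KOtBu, THF, 0 °C → rt
Reagents that add atoms: methyltriphenylphosphonium bromide, C[P+](c1ccccc1)(c1ccccc1)c1ccccc1.[Br-]
Why: Wittig methylenation of the hindered enal (the reaction that also converts β-cyclocitral into its vinyl analogue) gives the C11=C12 vinyl group, and the silyl enol ether is inert to the ylide.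

**Step 7**
Reactants: 10 triisopropyl{[(4aR)-4-ethenyl-3,4a,8,8-tetramethyl-2,4a,5,6,7,8-hexahydronaphthalen-1-yl]oxy}silane
Product: 11 (4aS,8aS)-4-ethenyl-3,4a,8,8-tetramethyl-4a,5,6,7,8,8a-hexahydronaphthalen-1(2H)-one (6-ketone, 5α-H, trans-fused)
Conditions: TBAF, AcOH, THF, 0 °C
Reagents that add atoms: none
Why: Fluoride cleaves the Si–O bond and the enolate is protonated at C5 by acetic acid from the α face, opposite the C10 methyl and the axial C4 methyl, which should give the trans-fused ketone, while the buffer keeps the enolate from equilibrating so that C8=C9 stays out of conjugation (desilylative ketonisation).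

**Step 8**
Reactants: 11 (4aS,8aS)-4-ethenyl-3,4a,8,8-tetramethyl-4a,5,6,7,8,8a-hexahydronaphthalen-1(2H)-one
Product: 13 (2S,4aS,8aS)-4-ethenyl-2-hydroxy-3,4a,8,8-tetramethyl-4a,5,6,7,8,8a-hexahydronaphthalen-1(2H)-one (7α-OH), via potassium dienolate 12 (not isolated)
Conditions: KHMDS, THF, −78 °C; 3-phenyl-2-(phenylsulfonyl)oxaziridine, −78 °C; aq. NH4Cl
Reagents that add atoms: 3-phenyl-2-(phenylsulfonyl)oxaziridine, O=S(=O)(N1OC1c1ccccc1)c1ccccc1
Why: KHMDS removes the more acidic and less hindered C7 proton (α to the ketone and allylic) to give dienolate 12, which is hydroxylated at its α-carbon from the α face, away from the C10 and axial C4 methyl groups, to set 7α-OH (Davis oxidation).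

**Step 9**
Reactants: 13 (2S,4aS,8aS)-4-ethenyl-2-hydroxy-3,4a,8,8-tetramethyl-4a,5,6,7,8,8a-hexahydronaphthalen-1(2H)-one
Product: 14 (1S,2S,4aS,8aS)-4-ethenyl-3,4a,8,8-tetramethyl-1,2,4a,5,6,7,8,8a-octahydronaphthalene-1,2-diol (6β,7α-diol)
Conditions: NaBH4, MeOH/CH2Cl2, −40 → 0 °C
Reagents that add atoms: none
Why: Hydride attacks the C6 ketone from the α face because the β face is blocked by the syn-axial C10 and C4β methyl groups, which gives the axial 6β-alcohol and thus the trans-diol (substrate-controlled borohydride reduction, as with 6-oxo steroids).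

**Step 10**
Reactants: 14 (1S,2S,4aS,8aS)-4-ethenyl-3,4a,8,8-tetramethyl-1,2,4a,5,6,7,8,8a-octahydronaphthalene-1,2-diol
Product: 15 (1S,2S,4aS,8aS)-4-ethenyl-1-hydroxy-3,4a,8,8-tetramethyl-1,2,4a,5,6,7,8,8a-octahydronaphthalen-2-yl 3-methylbutanoate
Conditions: (Me2CHCH2CO)2O (1.1 equiv), DMAP (cat.), pyridine, CH2Cl2, 0 °C
Reagents that add atoms: 3-methylbutanoic anhydride, CC(C)CC(=O)OC(=O)CC(C)C
Why: The allylic 7α-hydroxyl is far more accessible than the 6β-hydroxyl, which sits between two syn-axial methyl groups, so one equivalent of anhydride under DMAP catalysis should acylate O7 only, and the trans-diaxial geometry prevents acyl migration.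

**Step 11**
Reactants: 15 (1S,2S,4aS,8aS)-4-ethenyl-1-hydroxy-3,4a,8,8-tetramethyl-1,2,4a,5,6,7,8,8a-octahydronaphthalen-2-yl 3-methylbutanoate
Product: 16 (1S,2S,4aS,8aS)-1-(acetyloxy)-4-ethenyl-3,4a,8,8-tetramethyl-1,2,4a,5,6,7,8,8a-octahydronaphthalen-2-yl 3-methylbutanoate
Conditions: Ac2O, DMAP, Et3N, CH2Cl2, 40 °C
Reagents that add atoms: acetic anhydride, CC(=O)OC(C)=O
Why: DMAP-catalysed acetylation under forcing conditions esterifies the remaining hindered axial 6β-hydroxyl, and the neighbouring ester cannot migrate across the trans-diaxial diol.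

**Step 12**
Reactants: 17 2-(trimethylsilyl)ethan-1-ol; 18 2,2,6-trimethyl-4H-1,3-dioxin-4-one
Product: 20 2-(trimethylsilyl)ethyl 3-oxobutanoate, via acetylketene 19 (not isolated)
Conditions: xylene, 140 °C, acetone distilled off
Reagents that add atoms: none
Why: Thermal retro-[4+2] of the dioxinone releases acetylketene 19, which the alcohol traps as the β-keto ester (acetoacetylation).

**Step 13**
Reactants: 20 2-(trimethylsilyl)ethyl 3-oxobutanoate
Product: 21 2-(trimethylsilyl)ethyl (2E)-3-{[(trifluoromethyl)sulfonyl]oxy}but-2-enoate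
Conditions: Tf2O, aq. Me4NOH, hexanes, 5 °C → rt
Reagents that add atoms: trifluoromethanesulfonic anhydride, O=S(=O)(OS(=O)(=O)C(F)(F)F)C(F)(F)F
Why: With the non-chelating tetramethylammonium counter-ion the β-keto ester enolate is triflated as the E isomer (triflate trans to the ester), which fixes the later C13=C14 geometry (stereoselective enol triflate formation).

**Step 14**
Reactants: 16 (1S,2S,4aS,8aS)-1-(acetyloxy)-4-ethenyl-3,4a,8,8-tetramethyl-1,2,4a,5,6,7,8,8a-octahydronaphthalen-2-yl 3-methylbutanoate; 21 2-(trimethylsilyl)ethyl (2E)-3-{[(trifluoromethyl)sulfonyl]oxy}but-2-enoate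
Product: 23 2-(trimethylsilyl)ethyl (2E)-5-[(3S,4S,4aS,8aS)-4-(acetyloxy)-2,5,5,8a-tetramethyl-3-[(3-methylbutanoyl)oxy]-3,4,4a,5,6,7,8,8a-octahydronaphthalen-1-yl]-3-methylpent-2-enoate, via B-alkyl-9-borabicyclononane 22 (not isolated)
Conditions: 9-BBN, THF, 0 °C → rt; then 21, Pd(dppf)Cl2 (5 mol %), aq. K3PO4, DMF, rt
Reagents that add atoms: 9-borabicyclo[3.3.1]nonane, [H]B1C2CCCC1CCC2 (its boron is found in 22 only)
Why: 9-BBN adds only to the terminal vinyl group (boron at C12; the tetrasubstituted C8=C9 bond and the esters are inert), and B-alkyl Suzuki–Miyaura coupling of 22 with the activated enol triflate forms C12–C13 with retention of the E geometry.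

**Step 15**
Reactants: 23 2-(trimethylsilyl)ethyl (2E)-5-[(3S,4S,4aS,8aS)-4-(acetyloxy)-2,5,5,8a-tetramethyl-3-[(3-methylbutanoyl)oxy]-3,4,4a,5,6,7,8,8a-octahydronaphthalen-1-yl]-3-methylpent-2-enoate
Product: 24 (2E)-5-[(3S,4S,4aS,8aS)-4-(acetyloxy)-2,5,5,8a-tetramethyl-3-[(3-methylbutanoyl)oxy]-3,4,4a,5,6,7,8,8a-octahydronaphthalen-1-yl]-3-methylpent-2-enoic acid (6β-acetoxy-7α-isovaleryloxylabda-8,13E-dien-15-oic acid)
Conditions: TBAF, THF, 0 °C; dilute aq. HCl work-up
Reagents that add atoms: none
Why: Fluoride-induced β-elimination of the 2-(trimethylsilyl)ethyl ester frees the acid under conditions that should neither hydrolyse the acetate and isovalerate nor ionise the allylic C7 ester.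

**Compound list**

1 | β-cyclocitral (2,6,6-trimethylcyclohex-1-ene-1-carbaldehyde) | O=CC1=C(C)CCCC1(C)C | starting material
2 | 1-(2,6,6-trimethylcyclohex-1-en-1-yl)ethan-1-ol (racemic) | CC(O)C1=C(C)CCCC1(C)C | intermediate
3 | 1-(2,6,6-trimethylcyclohex-1-en-1-yl)ethan-1-one | CC(=O)C1=C(C)CCCC1(C)C | intermediate
4 | triisopropyl{[1-(2,6,6-trimethylcyclohex-1-en-1-yl)ethenyl]oxy}silane | C=C(O[Si](C(C)C)(C(C)C)C(C)C)C1=C(C)CCCC1(C)C | intermediate
5 | but-2-yn-1-ol | CC#CCO | starting material
6 | but-2-ynal | CC#CC=O | intermediate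
7 | iminium ion from 6 and the cis-imidazolidinone catalyst, trifluoroacetate (not isolated; configuration of the catalyst not encoded in the SMILES of 7 and 8) | CC#CC=[N+]1C(C(C)(C)C)N(C)C(=O)C1Cc1ccccc1.[O-]C(=O)C(F)(F)F | intermediate
8 | iminium ion of 9 with the same catalyst, trifluoroacetate (not isolated) | C(=[N+]3C(C(C)(C)C)N(C)C(=O)C3Cc3ccccc3)C1=C(C)CC(O[Si](C(C)C)(C(C)C)C(C)C)=C2C(C)(C)CCC[C@]12C.[O-]C(=O)C(F)(F)F | intermediate
9 | (8aS)-2,5,5,8a-tetramethyl-4-[(triisopropylsilyl)oxy]-3,5,6,7,8,8a-hexahydronaphthalene-1-carbaldehyde | O=CC1=C(C)CC(O[Si](C(C)C)(C(C)C)C(C)C)=C2C(C)(C)CCC[C@]12C | intermediate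
10 | triisopropyl{[(4aR)-4-ethenyl-3,4a,8,8-tetramethyl-2,4a,5,6,7,8-hexahydronaphthalen-1-yl]oxy}silane | C=CC1=C(C)CC(O[Si](C(C)C)(C(C)C)C(C)C)=C2C(C)(C)CCC[C@]12C | intermediate
11 | (4aS,8aS)-4-ethenyl-3,4a,8,8-tetramethyl-4a,5,6,7,8,8a-hexahydronaphthalen-1(2H)-one | O=C1CC(C)=C(C=C)[C@@]2(C)CCCC(C)(C)[C@H]12 | intermediate
12 | potassium dienolate of 11 (O–C6=C7) (not isolated) | [K+].[O-]C1=CC(C)=C(C=C)[C@@]2(C)CCCC(C)(C)[C@H]12 | intermediate
13 | (2S,4aS,8aS)-4-ethenyl-2-hydroxy-3,4a,8,8-tetramethyl-4a,5,6,7,8,8a-hexahydronaphthalen-1(2H)-one | O=C1[C@@H](O)C(C)=C(C=C)[C@@]2(C)CCCC(C)(C)[C@H]12 | intermediate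
14 | (1S,2S,4aS,8aS)-4-ethenyl-3,4a,8,8-tetramethyl-1,2,4a,5,6,7,8,8a-octahydronaphthalene-1,2-diol | O[C@@H]1[C@@H](O)C(C)=C(C=C)[C@@]2(C)CCCC(C)(C)[C@H]12 | intermediate
15 | (1S,2S,4aS,8aS)-4-ethenyl-1-hydroxy-3,4a,8,8-tetramethyl-1,2,4a,5,6,7,8,8a-octahydronaphthalen-2-yl 3-methylbutanoate | O[C@@H]1[C@@H](OC(=O)CC(C)C)C(C)=C(C=C)[C@@]2(C)CCCC(C)(C)[C@H]12 | intermediate
16 | (1S,2S,4aS,8aS)-1-(acetyloxy)-4-ethenyl-3,4a,8,8-tetramethyl-1,2,4a,5,6,7,8,8a-octahydronaphthalen-2-yl 3-methylbutanoate | CC(=O)O[C@@H]1[C@@H](OC(=O)CC(C)C)C(C)=C(C=C)[C@@]2(C)CCCC(C)(C)[C@H]12 | intermediate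
17 | 2-(trimethylsilyl)ethan-1-ol | C[Si](C)(C)CCO | starting material
18 | 2,2,6-trimethyl-4H-1,3-dioxin-4-one | CC1=CC(=O)OC(C)(C)O1 | starting material
19 | acetylketene (not isolated) | CC(=O)C=C=O | intermediate
20 | 2-(trimethylsilyl)ethyl 3-oxobutanoate | CC(=O)CC(=O)OCC[Si](C)(C)C | intermediate
21 | 2-(trimethylsilyl)ethyl (2E)-3-{[(trifluoromethyl)sulfonyl]oxy}but-2-enoate | C/C(OS(=O)(=O)C(F)(F)F)=C\C(=O)OCC[Si](C)(C)C | intermediate
22 | B-alkyl-9-BBN from 16, boron on C12 (not isolated) | CC(=O)O[C@@H]1[C@@H](OC(=O)CC(C)C)C(C)=C(CCB3C4CCCC3CCC4)[C@@]2(C)CCCC(C)(C)[C@H]12 | intermediate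
23 | 2-(trimethylsilyl)ethyl ester of the target acid | CC(=O)O[C@@H]1[C@@H](OC(=O)CC(C)C)C(C)=C(CC/C(C)=C/C(=O)OCC[Si](C)(C)C)[C@@]2(C)CCCC(C)(C)[C@H]12 | intermediate
24 | 6β-acetoxy-7α-(3-methylbutanoyloxy)labda-8,13E-dien-15-oic acid | CC(=O)O[C@@H]1[C@@H](OC(=O)CC(C)C)C(C)=C(CC/C(C)=C/C(=O)O)[C@@]2(C)CCCC(C)(C)[C@H]12 | target

**Totals**

Total step count: 15. Longest linear sequence: 12 steps (steps 1–3, 5–11, 14, 15).

**Steps most likely to fail**

Step 5 (Proposed new method). The first bond may form without ring closure (protodesilylation to an open-chain Michael adduct), the amine may be consumed by conjugate addition to the ynal, or discrimination between the faces of C10 may be poor. The fallback uses known chemistry, sets out from 4 and comes back at 9. Diene 4 and methyl but-2-ynoate are combined neat without catalyst (140 °C in a sealed tube, or 12 kbar at 40 °C), a Diels–Alder reaction of the kind known for 2,6,6-trimethyl-1-vinylcyclohexene and acetylenic esters, to give racemic methyl 2,5,5,8a-tetramethyl-4-[(triisopropylsilyl)oxy]-3,5,6,7,8,8a-hexahydronaphthalene-1-carboxylate F1. DIBAL-H (CH2Cl2, −78 °C) reduces it to racemic {2,5,5,8a-tetramethyl-4-[(triisopropylsilyl)oxy]-3,5,6,7,8,8a-hexahydronaphthalen-1-yl}methanol F2. Preparative chromatography on a chiral stationary phase gives {(8aR)-2,5,5,8a-tetramethyl-4-[(triisopropylsilyl)oxy]-3,5,6,7,8,8a-hexahydronaphthalen-1-yl}methanol F3, which has the spatial arrangement of 9 at C10, and MnO2 oxidises it to 9.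

Step 8. Proton transfer between the dienolate and ketone or product may move the C8=C9 double bond into conjugation or transpose the α-ketol, and attack at the γ-carbon or on the β face may compete. The fallback sets out from 11 and comes back at 13. TMSOTf/Et3N converts 11 into {[(4aS,8aS)-4-ethenyl-3,4a,8,8-tetramethyl-4a,5,6,7,8,8a-hexahydronaphthalen-1-yl]oxy}trimethylsilane F4. Dimethyldioxirane (acetone, −40 °C) epoxidises its electron-rich C6=C7 enol ether bond from the α face, and work-up with dilute citric acid opens the silyloxy epoxide to 13 (Rubottom oxidation), so that no free enolate is present beside the product.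

Step 11. Acylation of the hindered axial 6β-hydroxyl may be slow, and forcing conditions may cause elimination or loss of the allylic ester. The fallback sets out from 13 and comes back at 16. Ketol 13 is first acylated with 3-methylbutanoic anhydride/DMAP to (2S,4aS,8aS)-4-ethenyl-3,4a,8,8-tetramethyl-1-oxo-1,2,4a,5,6,7,8,8a-octahydronaphthalen-2-yl 3-methylbutanoate F5. Its ketone is reduced from the α face with LiAlH(OtBu)3 (THF, −78 °C), and the aluminium 6β-alkoxide, a much better nucleophile than the neutral alcohol, is acetylated in the same flask with Ac2O/DMAP/pyridine (reductive acetylation) to give 16.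

**Further compounds**

F1 | step 5 | racemic methyl 2,5,5,8a-tetramethyl-4-[(triisopropylsilyl)oxy]-3,5,6,7,8,8a-hexahydronaphthalene-1-carboxylate | COC(=O)C1=C(C)CC(O[Si](C(C)C)(C(C)C)C(C)C)=C2C(C)(C)CCCC12C
F2 | step 5 | racemic {2,5,5,8a-tetramethyl-4-[(triisopropylsilyl)oxy]-3,5,6,7,8,8a-hexahydronaphthalen-1-yl}methanol | OCC1=C(C)CC(O[Si](C(C)C)(C(C)C)C(C)C)=C2C(C)(C)CCCC12C
F3 | step 5 | {(8aR)-2,5,5,8a-tetramethyl-4-[(triisopropylsilyl)oxy]-3,5,6,7,8,8a-hexahydronaphthalen-1-yl}methanol | OCC1=C(C)CC(O[Si](C(C)C)(C(C)C)C(C)C)=C2C(C)(C)CCC[C@]12C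
F4 | step 8 | {[(4aS,8aS)-4-ethenyl-3,4a,8,8-tetramethyl-4a,5,6,7,8,8a-hexahydronaphthalen-1-yl]oxy}trimethylsilane | C[Si](C)(C)OC1=CC(C)=C(C=C)[C@@]2(C)CCCC(C)(C)[C@H]12
F5 | step 11 | (2S,4aS,8aS)-4-ethenyl-3,4a,8,8-tetramethyl-1-oxo-1,2,4a,5,6,7,8,8a-octahydronaphthalen-2-yl 3-methylbutanoate | O=C1[C@@H](OC(=O)CC(C)C)C(C)=C(C=C)[C@@]2(C)CCCC(C)(C)[C@H]12
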